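**Retrosynthetic overview**

1. Target 17 ⇐ 16 by a late, catalyst-controlled bromochlorination of the homoprenyl alkene; the (S)-vinyl carbinol ⇐ methyl ketone (asymmetric sulfur-ylide epoxidation, then ylide homologation); the homoprenyl arm ⇐ exo-CHO (Wittig, B-alkyl Suzuki).
2. Key disconnection: keto aldehyde 10 ⇐ acyclic dihydroxy diketone 8 by a Prins–pinacol sequence whose final 1,2-shift contracts an 8-oxabicyclo[3.2.1]octyl cation to the 7-oxabicyclo[2.2.1]heptane.
3. Ring order: the oxolane forms first (cyclic oxocarbenium from the γ-hydroxy ketone), then the oxane by Prins closure, then the contraction, which completes the cyclohexane; C1, C2 and C3 follow from C4 and the E-alkene.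
4. 8 ⇐ hex-5-en-2-one + methacrolein + an allyl donor + methyl vinyl ketone (two cross-metatheses and an anti-hydroxyallylation that sets C4).

Assumption: C1–C4 are the 7-oxabicyclo[2.2.1]heptane locants of the target (C1 = methyl-bearing bridgehead); the SMILES is read as (1S,2S,3S,4R) with (3S)-carbinol and (3S)-bromide side chains; allyl(diisopropylamino)dimethylsilane is treated as an allyl-transfer reagent.

**Route**

Step 1
Reactants: 1 hex-5-en-2-one; 2 methacrolein (5 equiv)
Product: 3 (2E)-2-methyl-6-oxohept-2-enal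
Conditions: second-generation Hoveyda–Grubbs catalyst RuCl2(H2IMes)(=CH-C6H4-2-OiPr) (3 mol%), CH2Cl2, 40 °C
Reagents that add atoms: none
Why: Olefin cross-metathesis of a terminal alkene with methacrolein gives the trisubstituted enal as the favoured E isomer, the geometry that later fixes C2.

Step 2
Reactants: 3 (2E)-2-methyl-6-oxohept-2-enal
Product: 5 (5E,7S,8R)-7,8-dihydroxy-6-methyldeca-5,9-dien-2-one, via borinate of the anti-hydroxyallylsilane 4 (not isolated)
Conditions: allyl(diisopropylamino)dimethylsilane, n-BuLi, TMEDA, Et2O, 0 °C; (+)-Ipc2BOMe (from (−)-α-pinene), −78 °C; BF3·OEt2; 3, −78 °C; then KF, KHCO3, 30% H2O2, THF/MeOH, rt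
Reagents that add atoms: allyl(diisopropylamino)dimethylsilane C=CC[Si](C)(C)N(C(C)C)C(C)C; hydrogen peroxide OO
Why: Brown-type allylboration with the (E)-γ-silylallyl-B(Ipc)2 reagent attacks only the aldehyde through a chair transition state (E-reagent gives anti, the Ipc groups set 7S,8R), and Tamao–Fleming oxidation replaces Si by OH with retention.

Step 3
Reactants: 5 (5E,7S,8R)-7,8-dihydroxy-6-methyldeca-5,9-dien-2-one; 6 methyl vinyl ketone (3 equiv)
Product: 7 (3E,5R,6S,7E)-5,6-dihydroxy-7-methyldodeca-3,7-diene-2,11-dione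
Conditions: second-generation Hoveyda–Grubbs catalyst RuCl2(H2IMes)(=CH-C6H4-2-OiPr) (5 mol%), CH2Cl2, 40 °C
Reagents that add atoms: none
Why: Olefin cross-metathesis of the monosubstituted allylic alkene with an enone partner gives the E-enone while the trisubstituted alkene is inert; no stereocenter is touched.

Step 4
Reactants: 7 (3E,5R,6S,7E)-5,6-dihydroxy-7-methyldodeca-3,7-diene-2,11-dione
Product: 8 (5R,6S,7E)-5,6-dihydroxy-7-methyldodec-7-ene-2,11-dione
Conditions: [(Ph3P)CuH]6 (0.4 equiv), H2O (3 equiv), THF, rt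
Reagents that add atoms: none
Why: Copper hydride conjugate reduction (Stryker reduction) saturates only the enone C=C and, unlike rhodium or ruthenium hydrides, does not isomerise the allylic carbinol; 8 equilibrates with its five-membered hemiketal.

Step 5
Reactants: 8 (5R,6S,7E)-5,6-dihydroxy-7-methyldodec-7-ene-2,11-dione
Product: 10 (1R,2S,3S,4S)-2,4-dimethyl-3-(3-oxobutyl)-7-oxabicyclo[2.2.1]heptane-2-carbaldehyde, via bicyclic ketal 9 (not isolated)
Conditions: PPTS (5 mol%), MgSO4, CH2Cl2, rt; then SnCl4 (2.2 equiv), −78 → −20 °C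
Reagents that add atoms: none
Why: Prins–pinacol rearrangement: SnCl4 opens the ketal to the five-membered oxocarbenium, the E-alkene closes on it in a chair (side chain equatorial, hence endo at C2 with exo H), and the tertiary 8-oxabicyclo[3.2.1]octyl cation contracts by a pinacol 1,2-shift of the ring C–C bond, which the axial C–O(Sn) of the anti diol leaves as the only aligned bond, so the extruded carbon becomes the exo-CHO at C3 (methyl endo) while C4 is retained and C1 is fixed by the bridge.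

Step 6
Reactants: 10 (1R,2S,3S,4S)-2,4-dimethyl-3-(3-oxobutyl)-7-oxabicyclo[2.2.1]heptane-2-carbaldehyde
Product: 11 4-[(1S,2S,3S,4R)-3-ethenyl-1,3-dimethyl-7-oxabicyclo[2.2.1]heptan-2-yl]butan-2-one
Conditions: Ph3PCH3Br (1.1 equiv), KN(SiMe3)2 (1.05 equiv), THF, 0 °C; then 10, −78 → −40 °C
Reagents that add atoms: methyltriphenylphosphonium bromide C[P+](c1ccccc1)(c1ccccc1)c1ccccc1.[Br-]
Why: Wittig methylenation with one equivalent of ylide at low temperature takes the aldehyde far faster than the methyl ketone, and the α-quaternary aldehyde cannot epimerise.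

Step 7
Reactants: 11 4-[(1S,2S,3S,4R)-3-ethenyl-1,3-dimethyl-7-oxabicyclo[2.2.1]heptan-2-yl]butan-2-one
Product: 12 (1S,2S,3S,4R)-3-ethenyl-1,3-dimethyl-2-{2-[(2S)-2-methyloxiran-2-yl]ethyl}-7-oxabicyclo[2.2.1]heptane
Conditions: Me3S(O)I (1.5 equiv), NaH (1.5 equiv), LaLi3(binaphthoxide)3 (5 mol%; BINOL antipode that gives the (2S)-oxirane), tris(2,4,6-trimethoxyphenyl)phosphine oxide (5 mol%), 5 Å MS, THF, rt
Reagents that add atoms: trimethylsulfoxonium iodide C[S+](C)(C)=O.[I-]
Why: Catalytic asymmetric Corey–Chaykovsky epoxidation of a methyl ketone, in which the lanthanum–lithium binaphthoxide catalyst alone sets the remote (S)-oxirane carbon.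

Step 8
Reactants: 12 (1S,2S,3S,4R)-3-ethenyl-1,3-dimethyl-2-{2-[(2S)-2-methyloxiran-2-yl]ethyl}-7-oxabicyclo[2.2.1]heptane; 13 1-bromo-2-methylprop-1-ene (2 equiv)
Product: 15 (1S,2S,3S,4R)-1,3-dimethyl-3-(4-methylpent-3-en-1-yl)-2-{2-[(2S)-2-methyloxiran-2-yl]ethyl}-7-oxabicyclo[2.2.1]heptane, via B-alkyl-9-BBN adduct 14 (not isolated)
Conditions: 9-BBN-H (1.5 equiv), THF, 0 → 50 °C; then 13, PdCl2(dppf) (5 mol%), 3 M aq K3PO4, DMF, 50 °C
Reagents that add atoms: none
Why: Anti-Markovnikov hydroboration of the only alkene followed by B-alkyl Suzuki–Miyaura coupling with the alkenyl bromide builds the homoprenyl arm; the oxirane is inert and no stereocenter is touched.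

Step 9
Reactants: 15 (1S,2S,3S,4R)-1,3-dimethyl-3-(4-methylpent-3-en-1-yl)-2-{2-[(2S)-2-methyloxiran-2-yl]ethyl}-7-oxabicyclo[2.2.1]heptane
Product: 16 (3S)-5-[(1S,2S,3S,4R)-1,3-dimethyl-3-(4-methylpent-3-en-1-yl)-7-oxabicyclo[2.2.1]heptan-2-yl]-3-methylpent-1-en-3-ol
Conditions: Me3SI (5 equiv), n-BuLi (4.8 equiv), THF, −10 °C → rt
Reagents that add atoms: trimethylsulfonium iodide C[S+](C)C.[I-]
Why: Epoxide-to-allylic-alcohol one-carbon homologation with excess dimethylsulfonium methylide: the ylide opens the oxirane at CH2 and the betaine eliminates Me2S, so the C–O bond at the stereocenter is never broken (retention).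

Step 10
Reactants: 16 (3S)-5-[(1S,2S,3S,4R)-1,3-dimethyl-3-(4-methylpent-3-en-1-yl)-7-oxabicyclo[2.2.1]heptan-2-yl]-3-methylpent-1-en-3-ol
Product: 17 (3S)-5-[(1S,2S,3S,4R)-3-[(3S)-3-bromo-4-chloro-4-methylpentyl]-1,3-dimethyl-7-oxabicyclo[2.2.1]heptan-2-yl]-3-methylpent-1-en-3-ol
Conditions: NBS (1.2 equiv), KCl (3 equiv, finely milled), BINAM-derived N-isopropyl bis[3,5-bis(trifluoromethyl)phenyl]urea (10 mol%; antipode that gives the (3S)-bromide), Ph3P=S (5 mol%), 1,2-difluorobenzene, −30 °C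
Reagents that add atoms: N-bromosuccinimide O=C1CCC(=O)N1Br; potassium chloride [K+].[Cl-]
Why: Proposed new method: hydrogen-bonding phase-transfer bromochlorination, in which Br+ (relayed by the sulfide Lewis base) adds reversibly and only to the electron-rich trisubstituted alkene, the diastereomeric bromiranium ions interconvert by olefin-to-olefin Br+ transfer, and the chiral bis-urea·chloride ion pair drawn from solid KCl opens one of them faster, anti and at the tertiary carbon (Markovnikov), setting the C–Br center under catalyst control; the closest known reactions are the titanium/Schiff-base-catalysed enantioselective bromochlorination of allylic alcohols and chiral bis-urea phase-transfer fluoride opening of episulfonium ions.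

**Compound list**

1 | hex-5-en-2-one | CC(=O)CCC=C | starting material
2 | methacrolein (2-methylprop-2-enal) | CC(=C)C=O | starting material
3 | (2E)-2-methyl-6-oxohept-2-enal | CC(=O)CC/C=C(\C)C=O | intermediate
4 | (5E,7S,8R)-7-[bis(isopinocampheyl)boryloxy]-8-[(diisopropylamino)dimethylsilyl]-6-methyldeca-5,9-dien-2-one | CC(=O)CC/C=C(\C)[C@H](OB([C@@H]1[C@@H](C)[C@@H]2C[C@H](C1)C2(C)C)[C@@H]1[C@@H](C)[C@@H]2C[C@H](C1)C2(C)C)[C@H]([Si](C)(C)N(C(C)C)C(C)C)C=C | intermediate
5 | (5E,7S,8R)-7,8-dihydroxy-6-methyldeca-5,9-dien-2-one (anti diol) | CC(=O)CC/C=C(\C)[C@H](O)[C@H](O)C=C | intermediate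
6 | methyl vinyl ketone (but-3-en-2-one) | CC(=O)C=C | starting material
7 | (3E,5R,6S,7E)-5,6-dihydroxy-7-methyldodeca-3,7-diene-2,11-dione | CC(=O)CC/C=C(\C)[C@H](O)[C@H](O)/C=C/C(C)=O | intermediate
8 | (5R,6S,7E)-5,6-dihydroxy-7-methyldodec-7-ene-2,11-dione | CC(=O)CC/C=C(\C)[C@H](O)[C@H](O)CCC(C)=O | intermediate
9 | (5E)-6-[(1R,3S,4R)-1-methyl-2,7-dioxabicyclo[2.2.1]heptan-3-yl]hept-5-en-2-one (alkenyl group endo) | CC(=O)CC/C=C(\C)[C@@H]1O[C@]2(C)CC[C@H]1O2 | intermediate
10 | (1R,2S,3S,4S)-2,4-dimethyl-3-(3-oxobutyl)-7-oxabicyclo[2.2.1]heptane-2-carbaldehyde (exo-CHO, endo-methyl, endo-oxobutyl) | CC(=O)CC[C@H]1[C@](C)(C=O)[C@H]2CC[C@]1(C)O2 | intermediate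
11 | 4-[(1S,2S,3S,4R)-3-ethenyl-1,3-dimethyl-7-oxabicyclo[2.2.1]heptan-2-yl]butan-2-one | CC(=O)CC[C@H]1[C@](C)(C=C)[C@H]2CC[C@]1(C)O2 | intermediate
12 | (1S,2S,3S,4R)-3-ethenyl-1,3-dimethyl-2-{2-[(2S)-2-methyloxiran-2-yl]ethyl}-7-oxabicyclo[2.2.1]heptane | C3[C@@](C)(O3)CC[C@H]1[C@](C)(C=C)[C@H]2CC[C@]1(C)O2 | intermediate
13 | 1-bromo-2-methylprop-1-ene | CC(C)=CBr | starting material
14 | 9-{2-[(1R,2S,3S,4S)-2,4-dimethyl-3-{2-[(2S)-2-methyloxiran-2-yl]ethyl}-7-oxabicyclo[2.2.1]heptan-2-yl]ethyl}-9-borabicyclo[3.3.1]nonane | C3[C@@](C)(O3)CC[C@H]1[C@](C)(CCB4C5CCCC4CCC5)[C@H]2CC[C@]1(C)O2 | intermediate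
15 | (1S,2S,3S,4R)-1,3-dimethyl-3-(4-methylpent-3-en-1-yl)-2-{2-[(2S)-2-methyloxiran-2-yl]ethyl}-7-oxabicyclo[2.2.1]heptane | C3[C@@](C)(O3)CC[C@H]1[C@](C)(CCC=C(C)C)[C@H]2CC[C@]1(C)O2 | intermediate
16 | (3S)-5-[(1S,2S,3S,4R)-1,3-dimethyl-3-(4-methylpent-3-en-1-yl)-7-oxabicyclo[2.2.1]heptan-2-yl]-3-methylpent-1-en-3-ol | C=C[C@@](C)(O)CC[C@H]1[C@](C)(CCC=C(C)C)[C@H]2CC[C@]1(C)O2 | intermediate
17 | (3S)-5-[(1S,2S,3S,4R)-3-[(3S)-3-bromo-4-chloro-4-methylpentyl]-1,3-dimethyl-7-oxabicyclo[2.2.1]heptan-2-yl]-3-methylpent-1-en-3-ol | C=C[C@@](C)(O)CC[C@H]1[C@](C)(CC[C@H](Br)C(C)(C)Cl)[C@H]2CC[C@]1(C)O2 | target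

**Step count and risks**

Total steps: 10. Longest linear sequence: 10 (from hex-5-en-2-one).

The three steps most likely to fail:

Step 5, the one-pot cation cascade, could be diverted by a boat closure, a hydride shift or chloride capture. Fallback, from 8 back to 10: run the closure as a separate halo-Prins reaction (TiCl4, CH2Cl2, −90 °C, cold quench) and isolate the chloro alcohol 4-[(1S,2R,3S,4R,5R)-3-chloro-4-hydroxy-1,3-dimethyl-8-oxabicyclo[3.2.1]octan-2-yl]butan-2-one F1, whose equatorial C–Cl bond is antiperiplanar to the ring C4–C5 bond. A silver-promoted semipinacol rearrangement of this halohydrin (AgBF4, 2,6-di-tert-butylpyridine, CH2Cl2, −40 °C) then contracts the ring to 10, with alkyl rather than hydride migration enforced by that alignment.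

Step 6 depends on discriminating a hindered aldehyde from an unhindered methyl ketone. Fallback, from 10 back to 11: Seyferth–Gilbert homologation with the Ohira–Bestmann reagent (dimethyl 1-diazo-2-oxopropylphosphonate, K2CO3, MeOH, 0 °C), which reacts only with aldehydes, gives the alkyne 4-[(1S,2S,3R,4R)-3-ethynyl-1,3-dimethyl-7-oxabicyclo[2.2.1]heptan-2-yl]butan-2-one F2. Lindlar semihydrogenation (Pd on CaCO3 poisoned with Pb(OAc)2, quinoline, H2, EtOAc) then gives 11.

Step 10 is the proposed new method; face selectivity without a directing group is untested, and the bridging ether oxygen could intercept the bromiranium ion. Fallback with known chemistry, from 16 back to 17: Shi epoxidation (D-fructose-derived ketone, Oxone (2KHSO5·KHSO4·K2SO4), K2CO3, MeCN/dimethoxymethane/H2O, 0 °C) oxidises only the trisubstituted alkene to the epoxide (3S)-5-[(1S,2S,3S,4R)-3-{2-[(2R)-3,3-dimethyloxiran-2-yl]ethyl}-1,3-dimethyl-7-oxabicyclo[2.2.1]heptan-2-yl]-3-methylpent-1-en-3-ol F3. Markovnikov chloride opening with TiCl(OiPr)3 (CH2Cl2, 0 °C) gives the chlorohydrin (3S)-5-[(1S,2S,3S,4R)-3-[(3R)-4-chloro-3-hydroxy-4-methylpentyl]-1,3-dimethyl-7-oxabicyclo[2.2.1]heptan-2-yl]-3-methylpent-1-en-3-ol F4 with the carbinol center untouched. Appel bromination of the secondary alcohol with inversion (PPh3, CBr4, 2,6-lutidine, CH2Cl2, 0 °C; the tertiary alcohol is not expected to react) gives 17.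

Further compounds
F1 | step 5 | 4-[(1S,2R,3S,4R,5R)-3-chloro-4-hydroxy-1,3-dimethyl-8-oxabicyclo[3.2.1]octan-2-yl]butan-2-one (chloride equatorial, hydroxyl axial) | CC(=O)CC[C@H]1[C@](C)(Cl)[C@H](O)[C@H]2CC[C@]1(C)O2
F2 | step 6 | 4-[(1S,2S,3R,4R)-3-ethynyl-1,3-dimethyl-7-oxabicyclo[2.2.1]heptan-2-yl]butan-2-one | CC(=O)CC[C@H]1[C@](C)(C#C)[C@H]2CC[C@]1(C)O2
F3 | step 10 | (3S)-5-[(1S,2S,3S,4R)-3-{2-[(2R)-3,3-dimethyloxiran-2-yl]ethyl}-1,3-dimethyl-7-oxabicyclo[2.2.1]heptan-2-yl]-3-methylpent-1-en-3-ol | C=C[C@@](C)(O)CC[C@H]1[C@](C)(CC[C@@H]3C(C)(C)O3)[C@H]2CC[C@]1(C)O2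
F4 | step 10 | (3S)-5-[(1S,2S,3S,4R)-3-[(3R)-4-chloro-3-hydroxy-4-methylpentyl]-1,3-dimethyl-7-oxabicyclo[2.2.1]heptan-2-yl]-3-methylpent-1-en-3-ol | C=C[C@@](C)(O)CC[C@H]1[C@](C)(CC[C@@H](O)C(C)(C)Cl)[C@H]2CC[C@]1(C)O2
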